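**Assumptions.** Positions are labelled by target (xenicane-type) numbering: C1 (ring C bearing C19 = CHO), C2 (bears C18 = CH2OAc), C3 (bears the side chain; C10 = side-chain methine), C4 (CHOH), C5 (CH2), C6(Me)=C7, C8 (CH2), C9 (=CH). The target is 2R,3R,4S,10S with C1=C9 E (ring-cis) and C6=C7 E (ring-trans). Compounds 1, 2, 4, 6 and 11 are taken as commercial. Nothing here has been run; selectivities are predictions.

**Retrosynthetic overview**
1. Target ⇐ bicyclic lactone 14, whose C18–O–C19 lactone is the latent CH2OAc/CHO pair (Weinreb opening, acetylation, amide→CHO, desilylation).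
2. Nine-membered ring ⇐ C7–C8 closure by intramolecular alkenylboronate/allyl acetate Suzuki coupling (new); it is formed after the γ-lactone.
3. C1=C9 ⇐ HWE of an α-phosphono lactone; E-C6=C7 ⇐ alkyne methylalumination/borylation; C4 ⇐ catalytic asymmetric propargylation.
4. C2–C3 bond and both stereocentres ⇐ enamine Michael addition of (S)-citronellal (supplies C10) to an alkylidene phosphonoacetate (new).

**Step 1**
Reactants: 1 2-[(tert-butyldimethylsilyl)oxy]acetaldehyde; 2 triethyl phosphonoacetate
Product: 3 ethyl (2E)-4-[(tert-butyldimethylsilyl)oxy]-2-(diethoxyphosphoryl)but-2-enoate (used as E/Z mixture)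
Conditions: TiCl4, N-methylmorpholine, THF, 0 °C → rt
Reagents that add atoms: none
Why: Knoevenagel condensation under Lehnert conditions gives the doubly activated alkene; its E/Z ratio is irrelevant because C1 becomes sp3 in step 2.

**Step 2**
Reactants: 4 (S)-citronellal [(3S)-3,7-dimethyloct-6-enal]; 3
Product: 5 ethyl (2RS,3S,4R,5S)-3-{[(tert-butyldimethylsilyl)oxy]methyl}-2-(diethoxyphosphoryl)-4-formyl-5,9-dimethyldec-8-enoate (target C2, C3, C10 set; C1 epimers)
Conditions: (S)-α,α-diphenylprolinol TMS ether (20 mol%), 4-nitrophenol (20 mol%), 4 (2 equiv), toluene (1 M), 0 °C → rt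
Reagents that add atoms: none
Why: Proposed new method: enamine (Hayashi–Jørgensen-type) Michael addition of an α-unbranched aldehyde to a β-substituted 2-phosphonoacrylate; the geminal P(O)(OEt)2/CO2Et pair activates the alkene like an alkylidene malonate (helped by H-bonding from the phenol), the (S)-catalyst's E-enamine reacts on the face remote from CPh2OTMS to fix C3 as R (same sense as its nitroalkene additions), and an acyclic synclinal transition state with CH2OTBS turned away from the pyrrolidine gives the syn C2/C3 pair (2S,3R in target numbering; C10 comes from 4; the C1 epimers converge in step 8); closest known reactions are diarylprolinol-silyl-ether-catalysed additions of aldehydes to nitroalkenes, alkylidene malonates and unsubstituted 2-phosphonoacrylate.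

**Step 3**
Reactants: 5; 6 allenylboronic acid pinacol ester
Product: 7 ethyl (2RS,3S,4R,5S)-3-{[(tert-butyldimethylsilyl)oxy]methyl}-2-(diethoxyphosphoryl)-4-[(1S)-1-hydroxybut-3-yn-1-yl]-5,9-dimethyldec-8-enoate
Conditions: (S)-TRIP phosphoric acid (10 mol%), 4 Å MS, toluene, −20 °C
Reagents that add atoms: none beyond 6 (C=C=CB1OC(C)(C)C(C)(C)O1, delivers CH2C≡CH)
Why: Chiral-phosphoric-acid-catalysed propargylation with an allenylboronate (cyclic SE2′ transition state) delivers the propargyl group to the Si face of the aldehyde under catalyst control to give 4S; the catalyst enantiomer is chosen by analogy with ArCHO, where (R)-TRIP gives Re-face attack.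

**Step 4**
Reactants: 7
Product: 8 diethyl {(3RS,4S)-4-[(4S,5R,6S)-4-hydroxy-6,10-dimethylundec-9-en-1-yn-5-yl]-2-oxooxolan-3-yl}phosphonate
Conditions: p-TsOH·H2O (cat.), MeOH, rt; then toluene, 50 °C
Reagents that add atoms: none
Why: Acid removes the primary TBS ether and the freed C18–OH lactonises onto the C19 ester, the γ-lactone being favoured over the δ-lactone from O4; no stereocentre is touched.

**Step 5**
Reactants: 8
Product: 9 diethyl {(3RS,4S)-4-[(4S,5R,6S)-4-[(tert-butyldimethylsilyl)oxy]-6,10-dimethylundec-9-en-1-yn-5-yl]-2-oxooxolan-3-yl}phosphonate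
Conditions: TBSOTf, 2,6-lutidine, CH2Cl2, −78 → 0 °C
Reagents that add atoms: TBSOTf, CC(C)(C)[Si](C)(C)OS(=O)(=O)C(F)(F)F
Why: Standard silylation of the hindered secondary C4–OH, so that only C18–OH is free in step 11.

**Step 6**
Reactants: 9
Product: 10 diethyl {(3RS,4S)-4-[(1E,4S,5R,6S)-4-[(tert-butyldimethylsilyl)oxy]-2,6,10-trimethyl-1-(4,4,5,5-tetramethyl-1,3,2-dioxaborolan-2-yl)undeca-1,9-dien-5-yl]-2-oxooxolan-3-yl}phosphonate
Conditions: Me3Al (4 equiv), Cp2ZrCl2 (0.5 equiv), H2O (1 equiv), CH2Cl2, −30 → 0 °C; then i-PrOBpin, 0 °C → rt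
Reagents that add atoms: trimethylaluminium, C[Al](C)C; 2-isopropoxy-4,4,5,5-tetramethyl-1,3,2-dioxaborolane, CC(C)OB1OC(C)(C)C(C)(C)O1
Why: Negishi Zr-catalysed syn-methylalumination (Me to C6, Al to C7) followed by Al→B exchange with retention sets the E-C6=C7 geometry; the C–H-acidic phosphonolactone should only be held as its aluminium enolate and return on work-up.

**Step 7**
Reactants: 11 (Z)-but-2-ene-1,4-diyl diacetate
Product: 12 2-oxoethyl acetate (acetoxyacetaldehyde, 2 equiv)
Conditions: O3, CH2Cl2, −78 °C; then Me2S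
Reagents that add atoms: ozone, [O-][O+]=O
Why: Ozonolysis with reductive work-up of the symmetric alkene gives two equivalents of the aldehyde.

**Step 8**
Reactants: 10; 12
Product: 13 2-[(3E,4R)-4-[(1E,4S,5R,6S)-4-[(tert-butyldimethylsilyl)oxy]-2,6,10-trimethyl-1-(4,4,5,5-tetramethyl-1,3,2-dioxaborolan-2-yl)undeca-1,9-dien-5-yl]-2-oxooxolan-3-ylidene]ethyl acetate
Conditions: NaH, THF, 0 °C; then 12, −40 → 0 °C
Reagents that add atoms: none
Why: Horner–Wadsworth–Emmons olefination of the α-phosphono-γ-lactone forms C1=C9, with the E isomer (C8 trans to C=O, cis to C2) expected to predominate; any Z isomer is separated or equilibrated (cat. I2, hν).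

**Step 9**
Reactants: 13
Product: 14 bicyclic lactone (2R,3R,4S,10S): γ-lactone C19(=O)–O–C18 fused at C1/C2 to the nine-membered ring, with C1=C9 (E, ring-cis), C6(Me)=C7 (E, ring-trans), C4–OTBS and the C3 side chain (the TBS ether of the 4-hydroxydictyolactone skeleton)
Conditions: Pd2(dba)3 (10 mol%), P(2-furyl)3 (40 mol%), CsF (3 equiv), THF/H2O 20:1, 0.002 M (syringe pump), 50 °C
Reagents that add atoms: none
Why: Proposed new method: intramolecular Suzuki–Miyaura alkenyl–allyl coupling as a nine-membered ring closure; Pd(0) ionises the allylic acetate to an η3-allyl (C8–C9–C1), the fluoride-activated alkenyl-Bpin transmetalates with retention, and reductive elimination at the unhindered CH2 terminus forms C7–C8, with only the C8/C2-cis allyl rotamer able to close so both alkene geometries are delivered and no stereocentre is created; closest known reactions are intermolecular Pd-catalysed alkenylboron/allyl acetate couplings to skipped dienes and B-alkyl Suzuki macrocyclisation forming the same C7–C8 bond of a nine-membered xenicane ring.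

**Step 10**
Reactants: 14
Product: 15 (1E,4E,7S,8R,9R)-7-[(tert-butyldimethylsilyl)oxy]-9-(hydroxymethyl)-N-methoxy-N,5-dimethyl-8-[(2S)-6-methylhept-5-en-2-yl]cyclonona-1,4-diene-1-carboxamide
Conditions: MeNH(OMe)·HCl, Me3Al, CH2Cl2, 0 °C → rt
Reagents that add atoms: N,O-dimethylhydroxylamine hydrochloride, CNOC.Cl
Why: Weinreb aminolysis of the lactone with Me2AlN(OMe)Me frees C18–OH and leaves C19 as the amide, which differentiates the two carbons.

**Step 11**
Reactants: 15
Product: 16 [(1R,2E,5E,8S,9R)-8-[(tert-butyldimethylsilyl)oxy]-2-[methoxy(methyl)carbamoyl]-6-methyl-9-[(2S)-6-methylhept-5-en-2-yl]cyclonona-2,5-dien-1-yl]methyl acetate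
Conditions: Ac2O, pyridine, DMAP (cat.), CH2Cl2, 0 °C (directly on crude 15)
Reagents that add atoms: acetic anhydride, CC(=O)OC(C)=O
Why: Acetylation of the only free hydroxyl, done at once so the γ-hydroxy amide cannot relactonise.

**Step 12**
Reactants: 16
Product: 17 [(1R,2E,5E,8S,9R)-8-[(tert-butyldimethylsilyl)oxy]-2-formyl-6-methyl-9-[(2S)-6-methylhept-5-en-2-yl]cyclonona-2,5-dien-1-yl]methyl acetate
Conditions: Cp2Zr(H)Cl (2 equiv), THF, rt, 15 min
Reagents that add atoms: none
Why: Schwartz-reagent reduction of the tertiary (Weinreb) amide stops at the aldehyde via a zirconated hemiaminal and tolerates the acetate and the trisubstituted alkenes.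

**Step 13**
Reactants: 17
Product: 18 hydroxyacetyldictyolal, [(1R,2E,5E,8S,9R)-2-formyl-8-hydroxy-6-methyl-9-[(2S)-6-methylhept-5-en-2-yl]cyclonona-2,5-dien-1-yl]methyl acetate
Conditions: HF·pyridine, THF/pyridine, 0 °C → rt
Reagents that add atoms: none
Why: Buffered fluoride removes the secondary TBS ether without affecting the enal, the acetate or the skipped diene.

**Compound list**
1 | 2-[(tert-butyldimethylsilyl)oxy]acetaldehyde | CC(C)(C)[Si](C)(C)OCC=O | starting material
2 | triethyl phosphonoacetate | CCOC(=O)CP(=O)(OCC)OCC | starting material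
3 | ethyl (2E)-4-(TBSO)-2-(diethoxyphosphoryl)but-2-enoate | CCOC(=O)/C(=C\CO[Si](C)(C)C(C)(C)C)P(=O)(OCC)OCC | intermediate
4 | (S)-citronellal | O=CC[C@@H](C)CCC=C(C)C | starting material
5 | Michael adduct (aldehyde, C1 epimers) | CC(C)(C)[Si](C)(C)OC[C@H]([C@H](C=O)[C@@H](C)CCC=C(C)C)C(C(=O)OCC)P(=O)(OCC)OCC | intermediate
6 | allenylboronic acid pinacol ester | C=C=CB1OC(C)(C)C(C)(C)O1 | starting material
7 | (4S)-homopropargylic alcohol | CC(C)(C)[Si](C)(C)OC[C@H]([C@H]([C@@H](O)CC#C)[C@@H](C)CCC=C(C)C)C(C(=O)OCC)P(=O)(OCC)OCC | intermediate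
8 | α-phosphono-γ-lactone, C4–OH | O=C1OC[C@H]([C@H]([C@@H](O)CC#C)[C@@H](C)CCC=C(C)C)C1P(=O)(OCC)OCC | intermediate
9 | α-phosphono-γ-lactone, C4–OTBS | O=C1OC[C@H]([C@H]([C@@H](O[Si](C)(C)C(C)(C)C)CC#C)[C@@H](C)CCC=C(C)C)C1P(=O)(OCC)OCC | intermediate
10 | (E)-alkenyl-Bpin phosphonolactone | O=C1OC[C@H]([C@H]([C@@H](O[Si](C)(C)C(C)(C)C)C/C(C)=C/B2OC(C)(C)C(C)(C)O2)[C@@H](C)CCC=C(C)C)C1P(=O)(OCC)OCC | intermediate
11 | (Z)-but-2-ene-1,4-diyl diacetate | CC(=O)OC/C=C\COC(C)=O | starting material
12 | 2-oxoethyl acetate | CC(=O)OCC=O | intermediate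
13 | (E)-alkylidene lactone with allylic acetate and alkenyl-Bpin | O=C1OC[C@H]([C@H]([C@@H](O[Si](C)(C)C(C)(C)C)C/C(C)=C/B2OC(C)(C)C(C)(C)O2)[C@@H](C)CCC=C(C)C)/C1=C\COC(C)=O | intermediate
14 | bicyclic lactone (4-O-TBS) | O=C2OC[C@H]1/C2=C\C/C=C(\C)C[C@H](O[Si](C)(C)C(C)(C)C)[C@@H]1[C@@H](C)CCC=C(C)C | intermediate
15 | hydroxy Weinreb amide | OC[C@H]1/C(C(=O)N(C)OC)=C\C/C=C(\C)C[C@H](O[Si](C)(C)C(C)(C)C)[C@@H]1[C@@H](C)CCC=C(C)C | intermediate
16 | acetoxy Weinreb amide | CC(=O)OC[C@H]1/C(C(=O)N(C)OC)=C\C/C=C(\C)C[C@H](O[Si](C)(C)C(C)(C)C)[C@@H]1[C@@H](C)CCC=C(C)C | intermediate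
17 | 4-O-TBS-hydroxyacetyldictyolal | CC(=O)OC[C@H]1/C(C=O)=C\C/C=C(\C)C[C@H](O[Si](C)(C)C(C)(C)C)[C@@H]1[C@@H](C)CCC=C(C)C | intermediate
18 | hydroxyacetyldictyolal | CC(=O)OC[C@H]1/C(C=O)=C\C/C=C(\C)C[C@H](O)[C@@H]1[C@@H](C)CCC=C(C)C | target

**Total steps:** 13. **Longest linear sequence:** 12 (steps 1–6 and 8–13); step 7 is a one-step side branch.

**Three steps most likely to fail**
1. Step 2 (proposed new Michael addition). Risks are low acceptor electrophilicity and the wrong C2/C3 topicity. Fallback (known chemistry): use the same catalyst with dimethyl 2-[2-(TBSO)ethylidene]malonate, an established syn-selective aldehyde→alkylidene malonate enamine Michael addition. After step 3, desilylative lactonisation and Krapcho dealkoxycarbonylation give the α-unsubstituted lactone. The alkylidene is then installed by lactone-enolate aldol with 12 and MsCl/DBU dehydration, rejoining at 13 without phosphonate or HWE.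
2. Step 9 (proposed new ring closure). Risks are branched coupling at C1 to give a seven-membered ring, diene formation by β-H loss, protodeboronation and oligomers. Fallback (known chemistry): HWE of 10 with acetaldehyde and kinetic deconjugation to the α-vinyl lactone, then iododeboronation to the E-alkenyl iodide. 9-BBN hydroboration and B-alkyl Suzuki macrocyclisation then close C7–C8, the reaction type precedented for this bond in nine-membered xenicane rings. LDA/PhSeBr and H2O2 (selenoxide elimination) restore C1=C9 and give 14.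
3. Step 6 (Zr/Al carbometalation next to a C–H-acidic phosphonolactone). Fallback: run the HWE first on 9 with 2-(PMBO)acetaldehyde so no acidic phosphonate remains. Then carboaluminate and iodinate (Me3Al, Cp2ZrCl2, −23 °C; I2), convert the E-alkenyl iodide to the boronate by Miyaura borylation, and exchange OPMB for OAc (DDQ; Ac2O) before step 9.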